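**Retrosynthetic overview**

1. The coumarin ether is made last by a Mitsunobu reaction of umbelliferone with the primary alcohol of a tetraol; the acyclic tertiary carbinol comes unchanged from (R)-linalool.
2. The ring is a cyclohexane-1,4-diol (C1: CH3/OH; C2: side chain; C3: two CH3; C4: H/OH). The C4–OH comes from hydroxyl-directed epoxidation of a C4=C5 alkene and hydride opening; the C1–OH comes from Baeyer–Villiger oxidation of a formyl group on C1.
3. Key disconnection: ring bonds C1–C6 and C2–C3, formed together in an enantioselective Diels–Alder reaction of Me2C=C(OSiR3)–CH=CH2 with the (E)-2-methyl-2-enal that carries the whole side chain. This is the only ring formed in the route; the coumarin is bought.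
4. Enabling feature: the two oxygenated ring carbons C1 and C4 are 1,4 to each other, with the gem-dimethyl carbon C3 beside C4 and the side-chain carbon C2 beside C1. C4–O is therefore the 2-oxy group of a diene whose electron-rich CMe2 terminus is C3, and C1–O is a masked formyl group on the α-carbon of the dienophile, so donor and acceptor are matched ("para" orientation).

Key step: step 7

Assumption: the oxazaborolidinium catalyst is taken to bind the 2-methyl-2-enal through its formyl group, as known for 2-substituted enals; on that model the (R)-catalyst gives the (1S,6S) cycloadduct, and with the opposite sense the (S)-catalyst would be used.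

**Route**

Step 1
Reactants: 1 (R)-linalool
Product: 3 (3R)-3,7-dimethyloct-6-ene-1,3-diol, via B-alkyl-9-BBN adduct 2 (not isolated)
Conditions: 9-BBN (1.5 equiv), THF, 0 °C → rt; then NaOH, H2O2, 0 °C → rt
Reagents that add atoms: hydrogen peroxide, OO
Why: Hydroboration–oxidation; 9-BBN adds anti-Markovnikov to the monosubstituted vinyl group much faster than to the trisubstituted alkene, and the stereocentre is not touched.

Step 2
Reactants: 3 (3R)-3,7-dimethyloct-6-ene-1,3-diol
Product: 5 (3R)-1,3-bis(benzyloxy)-3,7-dimethyloct-6-ene, via mono-benzyl ether 4 (not isolated)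
Conditions: NaH (3 equiv), BnBr (2.5 equiv), Bu4NI (cat.), DMF, 0 → 50 °C
Reagents that add atoms: benzyl bromide, BrCc1ccccc1
Why: Williamson etherification; the primary alkoxide reacts first and the tertiary alkoxide follows with iodide catalysis and gentle heating, so both hydroxyls are masked by groups that survive every later step and leave together in step 13.

Step 3
Reactants: 5 (3R)-1,3-bis(benzyloxy)-3,7-dimethyloct-6-ene
Product: 7 (4R)-4,6-bis(benzyloxy)-4-methylhexanal, via ozonide 6 (not isolated)
Conditions: O3, CH2Cl2, −78 °C (indicator end point); then PPh3, −78 °C → rt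
Reagents that add atoms: ozone, [O-][O+]=O
Why: Ozonolysis with reductive work-up cleaves the only C=C bond to the aldehyde; benzyl ethers are inert to ozone at −78 °C on this time scale.

Step 4
Reactants: 7 (4R)-4,6-bis(benzyloxy)-4-methylhexanal; 8 2-(triphenyl-λ5-phosphanylidene)propanal
Product: 9 (2E,6R)-6,8-bis(benzyloxy)-2,6-dimethyloct-2-enal
Conditions: toluene, 90 °C
Reagents that add atoms: none
Why: Wittig olefination with a formyl-stabilised ylide should give the trisubstituted enal with the (E) geometry (side chain trans to CHO), and the aliphatic aldehyde reacts much faster than the product enal.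

Step 5
Reactants: 10 4-methylpent-1-en-3-ol
Product: 11 4-methylpent-1-en-3-one
Conditions: activated MnO2 (excess), CH2Cl2, rt; filtered solution used directly
Reagents that add atoms: none
Why: Allylic alcohol oxidation with MnO2 gives the volatile vinyl ketone under neutral conditions that avoid its polymerisation.

Step 6
Reactants: 11 4-methylpent-1-en-3-one
Product: 12 triisopropyl[(4-methylpenta-1,3-dien-3-yl)oxy]silane
Conditions: TIPSOTf (1.1 equiv), Et3N (1.5 equiv), CH2Cl2, 0 °C → rt
Reagents that add atoms: triisopropylsilyl trifluoromethanesulfonate, CC(C)[Si](OS(=O)(=O)C(F)(F)F)(C(C)C)C(C)C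
Why: Soft enolisation and O-silylation; the ketone can enolise only toward the isopropyl carbon, so the 2-silyloxy diene with the Me2C= terminus is the only possible product and has no E/Z issue.

Step 7
Reactants: 9 (2E,6R)-6,8-bis(benzyloxy)-2,6-dimethyloct-2-enal; 12 triisopropyl[(4-methylpenta-1,3-dien-3-yl)oxy]silane (2 equiv)
Product: 14 (1S,2R)-2-[(3R)-3,5-bis(benzyloxy)-3-methylpentyl]-1,3,3-trimethyl-4-oxocyclohexane-1-carbaldehyde, via silyl enol ether cycloadduct 13 (not isolated)
Conditions: (R)-1-(2-methylphenyl)-3,3-diphenyltetrahydro-1H,3H-pyrrolo[1,2-c][1,3,2]oxazaborole (20 mol %), HNTf2 (20 mol %), CH2Cl2, −78 → −20 °C; then 48% aq. HF, MeCN, 0 °C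
Reagents that add atoms: none
Why: The N-protonated oxazaborolidine binds the formyl group of the s-trans enal 9, and diene 12 adds in a concerted but strongly asynchronous [4+2] cycloaddition in which the bond from the nucleophilic Me2C enol-ether terminus to the β-carbon of the enal runs ahead of the bond from the CH2 terminus to the α-carbon. The closest known reaction type is the chiral oxazaborolidinium-catalysed Diels–Alder reaction of 2-(trialkylsilyloxy)buta-1,3-dienes with 2-methyl-substituted enals, and Lewis-acid-promoted or thermal cycloadditions of dienes with a fully substituted terminus show that the cis-methyl group on the diene is tolerated. The cyclohexene ring is closed in the intermolecular suprafacial [4πs+2πs] mode (in the stepwise limit, Mukaiyama–Michael addition followed by 6-endo-trig Michael closure of the enolate on the silyl-activated vinyl ketone). The two new stereocentres of 14, C1 (CH3, CHO) and C2 (H, side chain), take their relative configuration from the (E) geometry of 9 (side chain cis to the ring methyl, trans to formyl) and their absolute configuration from the catalyst, whose phenyl group shields one face of the bound enal; both diene termini carry two identical groups, so there is no endo/exo issue and no further stereocentre. The step needs "para" regioselectivity and cycloaddition at C=C rather than Mukaiyama addition to C=O: the first is secured by the silyloxy group on the diene carbon next to the CMe2 terminus, reinforced by the two methyl groups, and the second by the formyl-bound, s-trans geometry of the enal in the catalyst complex. Aqueous HF then cleaves the silyl enol ether to the ketone without affecting the benzyl ethers or the non-enolisable aldehyde.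

Step 8
Reactants: 14 (1S,2R)-2-[(3R)-3,5-bis(benzyloxy)-3-methylpentyl]-1,3,3-trimethyl-4-oxocyclohexane-1-carbaldehyde
Product: 16 (3S,4S)-3-[(3R)-3,5-bis(benzyloxy)-3-methylpentyl]-4-hydroxy-2,2,4-trimethylcyclohexan-1-one, via formate ester 15 (not isolated)
Conditions: mCPBA (1.1 equiv), NaHCO3, CH2Cl2, 0 °C → rt; then K2CO3 (cat.), MeOH, rt
Reagents that add atoms: 3-chloroperoxybenzoic acid, OOC(=O)c1cccc(Cl)c1
Why: Baeyer–Villiger oxidation; the tertiary ring carbon migrates in preference to hydrogen with retention of configuration, the aldehyde should react faster than the ketone flanked by a quaternary carbon, and methanolysis of the formate frees the tertiary alcohol trans to the side chain.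

Step 9
Reactants: 16 (3S,4S)-3-[(3R)-3,5-bis(benzyloxy)-3-methylpentyl]-4-hydroxy-2,2,4-trimethylcyclohexan-1-one
Product: 17 N'-{(3S,4S)-3-[(3R)-3,5-bis(benzyloxy)-3-methylpentyl]-4-hydroxy-2,2,4-trimethylcyclohexylidene}-2,4,6-tri(propan-2-yl)benzenesulfonohydrazide
Conditions: 2,4,6-triisopropylbenzenesulfonyl hydrazide (1.2 equiv), HCl (cat.), THF, rt
Reagents that add atoms: 2,4,6-tri(propan-2-yl)benzenesulfonohydrazide, NNS(=O)(=O)c1c(C(C)C)cc(C(C)C)cc1C(C)C
Why: Hydrazone formation; arenesulfonyl hydrazides condense even with ketones next to a quaternary carbon, and the stereocentres are not involved.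

Step 10
Reactants: 17 the arenesulfonyl hydrazone
Product: 19 (1S,6S)-6-[(3R)-3,5-bis(benzyloxy)-3-methylpentyl]-1,5,5-trimethylcyclohex-3-en-1-ol, via vinyllithium alkoxide 18 (not isolated)
Conditions: n-BuLi (3.3 equiv), THF, −78 → 0 °C; then H2O
Reagents that add atoms: none
Why: Shapiro reaction; α-deprotonation is possible only at the ring CH2 because the other α-carbon is quaternary, so loss of sulfinate and N2 gives a single vinyllithium, and protonation gives the alkene with the former carbonyl carbon as CH=.

Step 11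
Reactants: 19 (1S,6S)-6-[(3R)-3,5-bis(benzyloxy)-3-methylpentyl]-1,5,5-trimethylcyclohex-3-en-1-ol
Product: 20 (1R,3S,4S,6S)-4-[(3R)-3,5-bis(benzyloxy)-3-methylpentyl]-3,5,5-trimethyl-7-oxabicyclo[4.1.0]heptan-3-ol
Conditions: VO(acac)2 (5 mol %), t-BuOOH (1.5 equiv), toluene, rt → 40 °C
Reagents that add atoms: tert-butyl hydroperoxide, CC(C)(C)OO
Why: Hydroxyl-directed vanadium-catalysed epoxidation; the homoallylic tertiary OH delivers the oxygen to its own face of the alkene, which is also the face away from the side chain, so the epoxide is formed cis to the OH.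

Step 12
Reactants: 20 the epoxy alcohol
Product: 21 (1S,2S,4R)-2-[(3R)-3,5-bis(benzyloxy)-3-methylpentyl]-1,3,3-trimethylcyclohexane-1,4-diol
Conditions: LiAlH4, THF, 0 °C → reflux
Reagents that add atoms: none
Why: SN2 hydride opening of the epoxide; hydride should attack the epoxide carbon remote from the gem-dimethyl carbon, because the other one is neopentylic and screened by the side chain, which leaves the oxygen on C4 with its configuration unchanged and cis to the tertiary OH.

Step 13
Reactants: 21 the dibenzyl triol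
Product: 22 (1S,2S,4R)-2-[(3R)-3,5-dihydroxy-3-methylpentyl]-1,3,3-trimethylcyclohexane-1,4-diol
Conditions: H2 (1 atm), Pd(OH)2/C, EtOH, rt
Reagents that add atoms: none
Why: Hydrogenolysis removes the primary and the tertiary benzyl ether together; no other reducible group is present.

Step 14
Reactants: 22 the tetraol; 23 7-hydroxy-2H-chromen-2-one (umbelliferone)
Product: 24 7-{[(3R)-5-[(1S,3R,6S)-3,6-dihydroxy-2,2,6-trimethylcyclohexyl]-3-hydroxy-3-methylpentyl]oxy}-2H-chromen-2-one
Conditions: PPh3, DIAD, THF, 0 °C → rt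
Reagents that add atoms: none
Why: Mitsunobu etherification; the acidic phenol should displace only the activated primary alcohol, since the two tertiary alcohols and the neopentylic secondary alcohol are too hindered to form reactive oxyphosphonium species.

**Compound list**

1 | (R)-linalool, (3R)-3,7-dimethylocta-1,6-dien-3-ol | CC(C)=CCC[C@@](C)(O)C=C | starting material
2 | (3S)-1-(9-borabicyclo[3.3.1]nonan-9-yl)-3,7-dimethyloct-6-en-3-ol | CC(C)=CCC[C@@](C)(O)CCB1C2CCCC1CCC2 | intermediate
3 | (3R)-3,7-dimethyloct-6-ene-1,3-diol | CC(C)=CCC[C@@](C)(O)CCO | intermediate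
4 | (3R)-1-(benzyloxy)-3,7-dimethyloct-6-en-3-ol | CC(C)=CCC[C@@](C)(O)CCOCc1ccccc1 | intermediate
5 | (3R)-1,3-bis(benzyloxy)-3,7-dimethyloct-6-ene | CC(C)=CCC[C@@](C)(OCc1ccccc1)CCOCc1ccccc1 | intermediate
6 | 5-[(3R)-3,5-bis(benzyloxy)-3-methylpentyl]-3,3-dimethyl-1,2,4-trioxolane (ozonide, ring carbon configuration undefined) | CC1(C)OOC(CC[C@@](C)(OCc2ccccc2)CCOCc2ccccc2)O1 | intermediate
7 | (4R)-4,6-bis(benzyloxy)-4-methylhexanal | O=CCC[C@@](C)(OCc1ccccc1)CCOCc1ccccc1 | intermediate
8 | 2-(triphenyl-λ5-phosphanylidene)propanal | CC(C=O)=P(c1ccccc1)(c1ccccc1)c1ccccc1 | starting material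
9 | (2E,6R)-6,8-bis(benzyloxy)-2,6-dimethyloct-2-enal | O=C/C(C)=C/CC[C@@](C)(OCc1ccccc1)CCOCc1ccccc1 | intermediate
10 | 4-methylpent-1-en-3-ol (racemic) | C=CC(O)C(C)C | starting material
11 | 4-methylpent-1-en-3-one | C=CC(=O)C(C)C | intermediate
12 | triisopropyl[(4-methylpenta-1,3-dien-3-yl)oxy]silane | CC(C)=C(O[Si](C(C)C)(C(C)C)C(C)C)C=C | intermediate
13 | (1S,6S)-6-[(3R)-3,5-bis(benzyloxy)-3-methylpentyl]-1,5,5-trimethyl-4-[(triisopropylsilyl)oxy]cyclohex-3-ene-1-carbaldehyde | CC1(C)C(O[Si](C(C)C)(C(C)C)C(C)C)=CC[C@](C)(C=O)[C@H]1CC[C@@](C)(OCc1ccccc1)CCOCc1ccccc1 | intermediate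
14 | (1S,2R)-2-[(3R)-3,5-bis(benzyloxy)-3-methylpentyl]-1,3,3-trimethyl-4-oxocyclohexane-1-carbaldehyde (side chain cis to ring CH3, trans to CHO) | CC1(C)C(=O)CC[C@](C)(C=O)[C@H]1CC[C@@](C)(OCc1ccccc1)CCOCc1ccccc1 | intermediate
15 | (1S,2S)-2-[(3R)-3,5-bis(benzyloxy)-3-methylpentyl]-1,3,3-trimethyl-4-oxocyclohexyl formate | CC1(C)C(=O)CC[C@](C)(OC=O)[C@H]1CC[C@@](C)(OCc1ccccc1)CCOCc1ccccc1 | intermediate
16 | (3S,4S)-3-[(3R)-3,5-bis(benzyloxy)-3-methylpentyl]-4-hydroxy-2,2,4-trimethylcyclohexan-1-one | CC1(C)C(=O)CC[C@](C)(O)[C@H]1CC[C@@](C)(OCc1ccccc1)CCOCc1ccccc1 | intermediate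
17 | N'-{(3S,4S)-3-[(3R)-3,5-bis(benzyloxy)-3-methylpentyl]-4-hydroxy-2,2,4-trimethylcyclohexylidene}-2,4,6-tri(propan-2-yl)benzenesulfonohydrazide | CC1(C)C(=NNS(=O)(=O)c2c(C(C)C)cc(C(C)C)cc2C(C)C)CC[C@](C)(O)[C@H]1CC[C@@](C)(OCc1ccccc1)CCOCc1ccccc1 | intermediate
18 | 4-lithio derivative of 19 as its lithium alkoxide (configuration as in 19) | CC1(C)C([Li])=CC[C@](C)(O[Li])[C@H]1CC[C@@](C)(OCc1ccccc1)CCOCc1ccccc1 | intermediate
19 | (1S,6S)-6-[(3R)-3,5-bis(benzyloxy)-3-methylpentyl]-1,5,5-trimethylcyclohex-3-en-1-ol | CC1(C)C=CC[C@](C)(O)[C@H]1CC[C@@](C)(OCc1ccccc1)CCOCc1ccccc1 | intermediate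
20 | (1R,3S,4S,6S)-4-[(3R)-3,5-bis(benzyloxy)-3-methylpentyl]-3,5,5-trimethyl-7-oxabicyclo[4.1.0]heptan-3-ol (epoxide cis to OH) | CC1(C)[C@@H]2O[C@@H]2C[C@](C)(O)[C@H]1CC[C@@](C)(OCc1ccccc1)CCOCc1ccccc1 | intermediate
21 | (1S,2S,4R)-2-[(3R)-3,5-bis(benzyloxy)-3-methylpentyl]-1,3,3-trimethylcyclohexane-1,4-diol | CC1(C)[C@H](O)CC[C@](C)(O)[C@H]1CC[C@@](C)(OCc1ccccc1)CCOCc1ccccc1 | intermediate
22 | (1S,2S,4R)-2-[(3R)-3,5-dihydroxy-3-methylpentyl]-1,3,3-trimethylcyclohexane-1,4-diol | CC1(C)[C@H](O)CC[C@](C)(O)[C@H]1CC[C@@](C)(O)CCO | intermediate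
23 | 7-hydroxy-2H-chromen-2-one (umbelliferone) | Oc1ccc2ccc(=O)oc2c1 | starting material
24 | 7-{[(3R)-5-[(1S,3R,6S)-3,6-dihydroxy-2,2,6-trimethylcyclohexyl]-3-hydroxy-3-methylpentyl]oxy}-2H-chromen-2-one | CC1(C)[C@H](O)CC[C@](C)(O)[C@H]1CC[C@@](C)(O)CCOc1ccc2ccc(=O)oc2c1 | target

**Step count and risks**

Total steps: 14. Longest linear sequence: 12 (steps 1–4 and 7–14).

Step 7. What may go wrong: the cycloaddition may be slow because the cis-methyl group twists the diene out of the s-cis form; the silyl enol ether may add to the formyl carbon instead of the C=C bond; or the catalyst may give poor facial control, which would appear as a mixture of diastereomers because the side-chain stereocentre is fixed. Fallback, setting out from 9 and 12 and coming back at 14: the cycloaddition is run with a stoichiometric achiral aluminium Lewis acid (Me2AlCl, or the AlBr3/AlMe3 mixture used for hindered silyloxy dienes) in CH2Cl2 at low temperature, followed by the same HF treatment. This should give 14 together with its ring-enantiomeric diastereomer, (1R,2S)-2-[(3R)-3,5-bis(benzyloxy)-3-methylpentyl]-1,3,3-trimethyl-4-oxocyclohexane-1-carbaldehyde F2, formed through the corresponding silyl enol ether, (1R,6R)-6-[(3R)-3,5-bis(benzyloxy)-3-methylpentyl]-1,5,5-trimethyl-4-[(triisopropylsilyl)oxy]cyclohex-3-ene-1-carbaldehyde F1, alongside 13. The two diastereomers are separated by preparative HPLC and 14 is carried on; stereocontrol by the catalyst is replaced by separation at the cost of half the material.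

Step 12. What may go wrong: loss of regiocontrol in the epoxide opening, with hydride attacking the neopentylic carbon under trans-diaxial control and placing the hydroxyl on the wrong ring carbon. Fallback, setting out from 20 and coming back at 22: the epoxide is isomerised with LiNEt2 in ether. Only the ring CH2 next to the epoxide carries a β-hydrogen, so the base-induced syn-elimination can give only one allylic alcohol, (1S,4R,6S)-6-[(3R)-3,5-bis(benzyloxy)-3-methylpentyl]-1,5,5-trimethylcyclohex-2-ene-1,4-diol F6, with the oxygen fixed on the carbon next to the gem-dimethyl group. Hydrogenation under the conditions of step 13 then saturates the ring alkene and removes both benzyl groups, giving 22 directly.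

Step 8. What may go wrong: incomplete chemoselectivity, with the peracid also oxidising the ring ketone to a lactone, or hydrogen migration giving the carboxylic acid. Fallback, setting out from 13 (isolated by omitting the HF treatment in step 7) and coming back at 19: the ketone is never unmasked. The silyl enol ether is converted with CsF and PhNTf2 in DME into the enol triflate, (4S,5S)-5-[(3R)-3,5-bis(benzyloxy)-3-methylpentyl]-4-formyl-4,6,6-trimethylcyclohex-1-en-1-yl trifluoromethanesulfonate F3, whose electron-poor double bond is inert to peracid. Baeyer–Villiger oxidation with mCPBA then gives the formate, (4S,5S)-5-[(3R)-3,5-bis(benzyloxy)-3-methylpentyl]-4-(formyloxy)-4,6,6-trimethylcyclohex-1-en-1-yl trifluoromethanesulfonate F4, and mild methanolysis (KHCO3, MeOH) the alcohol, (4S,5S)-5-[(3R)-3,5-bis(benzyloxy)-3-methylpentyl]-4-hydroxy-4,6,6-trimethylcyclohex-1-en-1-yl trifluoromethanesulfonate F5. Palladium-catalysed formate reduction (Pd(OAc)2, PPh3, Bu3N, HCO2H, DMF, 60 °C) replaces the triflate by hydrogen and gives 19, so steps 9 and 10 are not needed.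

**Further compounds**

F1 | step 7 | (1R,6R)-6-[(3R)-3,5-bis(benzyloxy)-3-methylpentyl]-1,5,5-trimethyl-4-[(triisopropylsilyl)oxy]cyclohex-3-ene-1-carbaldehyde | CC1(C)C(O[Si](C(C)C)(C(C)C)C(C)C)=CC[C@@](C)(C=O)[C@@H]1CC[C@@](C)(OCc1ccccc1)CCOCc1ccccc1
F2 | step 7 | (1R,2S)-2-[(3R)-3,5-bis(benzyloxy)-3-methylpentyl]-1,3,3-trimethyl-4-oxocyclohexane-1-carbaldehyde | CC1(C)C(=O)CC[C@@](C)(C=O)[C@@H]1CC[C@@](C)(OCc1ccccc1)CCOCc1ccccc1
F3 | step 8 | (4S,5S)-5-[(3R)-3,5-bis(benzyloxy)-3-methylpentyl]-4-formyl-4,6,6-trimethylcyclohex-1-en-1-yl trifluoromethanesulfonate | CC1(C)C(OS(=O)(=O)C(F)(F)F)=CC[C@](C)(C=O)[C@H]1CC[C@@](C)(OCc1ccccc1)CCOCc1ccccc1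
F4 | step 8 | (4S,5S)-5-[(3R)-3,5-bis(benzyloxy)-3-methylpentyl]-4-(formyloxy)-4,6,6-trimethylcyclohex-1-en-1-yl trifluoromethanesulfonate | CC1(C)C(OS(=O)(=O)C(F)(F)F)=CC[C@](C)(OC=O)[C@H]1CC[C@@](C)(OCc1ccccc1)CCOCc1ccccc1
F5 | step 8 | (4S,5S)-5-[(3R)-3,5-bis(benzyloxy)-3-methylpentyl]-4-hydroxy-4,6,6-trimethylcyclohex-1-en-1-yl trifluoromethanesulfonate | CC1(C)C(OS(=O)(=O)C(F)(F)F)=CC[C@](C)(O)[C@H]1CC[C@@](C)(OCc1ccccc1)CCOCc1ccccc1
F6 | step 12 | (1S,4R,6S)-6-[(3R)-3,5-bis(benzyloxy)-3-methylpentyl]-1,5,5-trimethylcyclohex-2-ene-1,4-diol | CC1(C)[C@H](O)C=C[C@](C)(O)[C@H]1CC[C@@](C)(OCc1ccccc1)CCOCc1ccccc1
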